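**Route to [(2S,3R,4R)-4-(3,4,5-trimethoxybenzyl)-2-(3,4,5-trimethoxyphenyl)oxolan-3-yl]methanol (12): six steps through a three-component palladium cascade, with the single enantiomer obtained by resolution on a chiral phase**

## Analysis of the target

Compound 12 is a 2,3,4-trisubstituted oxolane: O1, C2 with a 3,4,5-trimethoxyphenyl group, C3 with CH2OH, C4 with a 3,4,5-trimethoxybenzyl group (benzylic carbon C7'), and an unsubstituted C5H2. The three stereocentres are contiguous, (2S,3R,4R). The C2 aryl group is trans to the C3 hydroxymethyl group, which is cis to the C4 benzyl group, so the two aryl-bearing substituents lie on opposite faces, as in the lariciresinol family. Both arenes are identical and fully methylated, so no protecting group is needed; the reactive sites are the primary alcohol and the benzylic ether bond C2–O1. That bond is activated by the electron-rich ring: acids can ionise it, with loss of the C2 configuration, and hydrogen on palladium can cleave it. The difficulty is threefold: three adjacent stereocentres on a flexible five-membered ring, a 3,4-cis relationship that simple equilibration will not deliver, and an absolute configuration with no stereocentre outside the ring to relay from. The strategy rests on the chain O1–C5–C4–C7', which is a propargyl alcohol unit with C4 and C7' as the former alkyne carbons. The three bonds leaving that unit (O1–C2, C4–C3 and C7'–aryl) can be made in one flask, and C2–C3 with their aryl and one-carbon substituents correspond to an arylidene malonate.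

## Retrosynthetic reasoning

**12 to 11.** The hydroxymethyl carbon on C3 is taken back to the ethyl ester 11; no skeletal bond is cut. The ester is wanted for three reasons: it is the remnant of the malonate that serves as carbon nucleophile, it makes C3 epimerisable so that the 2,3-trans relationship can be set thermodynamically, and it shields one face of the ring next to C4. The forward reaction is a hydride reduction that must not disturb C3.

**11 to 10.** The C4–H and C7'–H bonds are removed, giving the benzylidene ester 10. C4 thus becomes the last stereocentre to be set, by addition of hydrogen to the ring face opposite the C3 ester. The forward hydrogenation must be governed by the adjacent ester and not by the more remote C2 aryl group, and it must spare the C2–O1 bond.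

**10 to 9.** Compound 10 is one enantiomer of the racemic trans ester 9; this is a separation, not a bond disconnection. C2 is created earlier in a step that holds no chiral information, so a resolution is unavoidable inside this strategy. It is placed after the hot decarboxylation so that any stress on C2 in that step is of no consequence, and before the two steps that relay C4 and keep C3.

**9 to 8.** A second ester is put back on C3, giving the malonate 8. This makes C3 a soft, stabilised carbanion centre able to attack an alkyne. The forward step removes one ester and leaves the remaining one trans to the C2 aryl group.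

**8 to 3, 4 and 5.** Three bonds are cut at once: O1–C2, C3–C4 and C7'–aryl. All three radiate from the propargyl unit of 4. Cutting here, and not at C2–C3, leaves that bond inside the simple achiral acceptor 3, and the second aryl group comes from the iodide 5. In the forward direction the alkoxide 6 from 4 adds to 3 to give the enolate 7. Its malonate carbon closes onto the alkyne while palladium delivers the aryl group of 5 to the other alkyne carbon. The whole carbon skeleton, with one surplus ester, results from one operation.

**3 to 1 and 2.** The C2=C3 double bond of 3 is cut by a condensation disconnection into the aldehyde 1 and the malonate 2.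

## Alternatives that were turned down

**Alternative 1: ring expansion of a cyclopropyl aldehyde.**
- Disconnection: O1–C2 of a 2,3-dihydrofuran with a C4=C5 enol ether, A1, traced to the cyclopropane carbaldehyde A2 in which the future C2 and C4 are still bonded.
- Forward key step: Sc(OTf)3 binds the formyl group of A2, the cyclopropane bond between the aryl-bearing and the formyl-bearing carbon breaks, and the enolate oxygen closes on the benzylic carbon (Cloke–Wilson rearrangement) to give A1.
- For: C3 passes unchanged out of the cyclopropane, so an enantioselective cyclopropanation would give absolute control without a resolution. On this point the alternative is stronger than the chosen route. Ring closure at the benzylic cation should place the aryl group trans to the C3 side chain. Hydrogenation of the enol ether of A1 anti to the bulky silyloxymethyl group should give 3,4-cis at least as reliably as the benzylidene hydrogenation used here.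
- Against: A2 is a fully substituted cyclopropane with a quaternary formyl/benzyl carbon and three stereocentres, and its preparation alone would take more steps than the whole chosen route. A1 combines an enol ether with the activated benzylic ether, both exposed to the Lewis acid that forms them, so re-ionisation at C2 and Friedel–Crafts attack on the electron-rich rings compete.
- Comparison: the chosen route gives up absolute control but builds the skeleton from three simple pieces in one flask and never exposes the benzylic ether to a Lewis acid.

**Alternative 2: cycloaddition of a carbonyl ylide to a butenolide.**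
- Disconnection: C2–C3 and C4–C5, with the C3 and C4 side chains tied together as a benzylic lactone that is opened later. This leads to the bicyclic lactone A3, the butenolide A4 and the α-chloro silylmethyl ether A5.
- Forward key step: CsF removes the silyl group of A5, chloride leaves, and the non-stabilised ylide adds across the alkene of A4 on the face away from its aryl group.
- For: the ring and two C–C bonds form in one step. The cis ring fusion fixes 3,4-cis by construction, which is stronger than a face-selective hydrogenation. The stereocentre of A4 relays the absolute configuration.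
- Against: nothing firm decides which ylide terminus bonds to the α-carbon, nor whether its aryl group ends exo, as 2,3-trans requires. The γ-hydrogen of A4 is benzylic, allylic and next to oxygen, so the basic fluoride medium can racemise it through the aromatic hydroxyfuran tautomer. Later the lactone benzylic C–O bond must be hydrogenolysed beside the C2–O1 bond, which carries the same aryl group, and the acid must then be reduced.
- Comparison: the chosen route never has to tell two trimethoxybenzylic C–O bonds apart and is shorter, since enantiopure A4 and moisture-sensitive A5 each need several steps. In exchange it relies on a hydrogenation for 3,4-cis.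

**Alternative 3: enantioselective carbene C–H insertion.**
- Disconnection: C2–C3 with the benzylidene in place, leading to the methyl ester A6 and the vinyldiazoacetate A7, a benzyl allyl ether.
- Forward key step: Rh2(S-DOSP)4 releases nitrogen from A7, and the donor–acceptor rhodium carbene inserts into the benzylic C–H bond next to oxygen (1,5-insertion) to close the oxolane.
- For: the catalyst sets C2, and with it C3, in the absolute sense, so no material is lost to a resolution. A6 is the methyl ester counterpart of 10, so the endgame would be the same two steps. On stereocontrol this alternative is stronger.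
- Against: A7 needs a trisubstituted alkene of defined geometry carrying both the diazo ester and the ether chain, which is a long linear preparation. Vinyldiazo compounds of this kind tend to cyclise to pyrazoles. The vinylcarbene can react at its vinylogous terminus or with the electron-rich arenes. Insertion at such an electron-rich benzylic position has much hydride-transfer character, which makes enantio- and cis/trans selectivity less secure; the cis ester usually forms first and must be epimerised.
- Comparison: the chosen route is about three steps shorter and uses only robust reaction types with a simple palladium catalyst. In place of catalytic asymmetric induction it offers brevity and a resolution only three steps from commercial materials.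

Key step: step 2

Remark on the chemistry: 7, 8 and 9 are racemic and are drawn as the enantiomer that is carried on to 12. The descriptor changes at C2 (R in 8, S from 9 on) and at C3 (S in the esters, R in 12) come from changed priorities, not from inversion. Compounds 1, 2, 4 and 5 are taken as commercial.

## Route

Step 1
Reactants: 1 3,4,5-trimethoxybenzaldehyde; 2 diethyl malonate
Product: 3 diethyl 2-(3,4,5-trimethoxybenzylidene)malonate
Conditions: piperidine (10 mol%), AcOH (10 mol%), toluene, reflux, Dean–Stark trap
Reagents that add atoms: none
Why: Knoevenagel condensation; amine catalysis and azeotropic removal of water should drive it to completion even with the electron-rich aldehyde. The two esters are identical, so no alkene isomer can arise.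

Step 2
Reactants: 3 diethyl 2-(3,4,5-trimethoxybenzylidene)malonate; 4 propargyl alcohol (prop-2-yn-1-ol); 5 5-iodo-1,2,3-trimethoxybenzene
Product: 8 diethyl (2RS,4Z)-2-(3,4,5-trimethoxyphenyl)-4-(3,4,5-trimethoxybenzylidene)oxolane-3,3-dicarboxylate (racemic), via lithium prop-2-yn-1-olate 6 (not isolated), via lithium enolate of the oxa-Michael adduct 7 (not isolated)
Conditions: 4, n-BuLi, THF, 0 °C; then 3; then 5, PdCl2(PPh3)2 (5 mol%)/n-BuLi (10 mol%), DMSO–THF, rt to 45 °C
Reagents that add atoms: none
Why: n-BuLi turns 4 into the alkoxide 6, which adds reversibly to the β-carbon of 3 (oxa-Michael addition, bond O1–C2) to give the malonate enolate 7. Zerovalent palladium, formed from PdCl2(PPh3)2 and n-BuLi, inserts into the C–I bond of 5, and the resulting arylpalladium iodide (divalent palladium) binds the alkyne of 7 as a π-acid. The malonate carbon then attacks the internal alkyne carbon on the side away from palladium (bond C3–C4), a 5-exo-dig closure that forms the oxolane, and the vinyl(aryl)palladium intermediate reductively eliminates with retention (bond C7'–aryl), so that the aryl group ends cis to C5 (Z alkene) and zerovalent palladium is returned. The closest known reaction type is this same palladium-mediated three-component coupling of propargyl alkoxides, alkylidene malonates and aryl halides to 4-benzylidene oxolanes. The only stereocentre, C2, is created in the oxa-Michael addition with no chiral element present, so 8 is racemic; the alkene geometry follows from the anti attack and is erased later. The step needs the cyclisation–coupling to outrun direct alkynylation of the arylpalladium species and the palladium-free closure to a 4-methylidene oxolane: the lithium counter-ion keeps the uncatalysed closure slow, the short tether O1–C5 lets the carbanion reach only C4 (6-endo attack at the terminal carbon is strained), and the irreversible ring closure pulls the Michael equilibrium forward.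

Step 3
Reactants: 8 diethyl (2RS,4Z)-2-(3,4,5-trimethoxyphenyl)-4-(3,4,5-trimethoxybenzylidene)oxolane-3,3-dicarboxylate (racemic)
Product: 9 ethyl (2S*,3S*,4Z)-2-(3,4,5-trimethoxyphenyl)-4-(3,4,5-trimethoxybenzylidene)oxolane-3-carboxylate (racemic 2,3-trans ester)
Conditions: LiCl, H2O, DMSO, 140–150 °C
Reagents that add atoms: none
Why: Krapcho dealkoxycarbonylation: chloride dealkylates one ester by SN2 attack on its ethyl group, the carboxylate loses CO2 to an ester enolate that is also allylic, and water protonates it at C3. The C3–H of the product is acidic enough to equilibrate under the mildly basic conditions, which should favour the 2,3-trans ester with the ester away from the C2 aryl group (thermodynamic control of C3 relative to C2).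

Step 4
Reactants: 9 ethyl (2S*,3S*,4Z)-2-(3,4,5-trimethoxyphenyl)-4-(3,4,5-trimethoxybenzylidene)oxolane-3-carboxylate (racemic 2,3-trans ester)
Product: 10 ethyl (2S,3S,4Z)-2-(3,4,5-trimethoxyphenyl)-4-(3,4,5-trimethoxybenzylidene)oxolane-3-carboxylate
Conditions: preparative chiral SFC, amylose tris(3,5-dimethylphenylcarbamate) phase, CO2/i-PrOH
Reagents that add atoms: none
Why: Resolution by chromatography on a polysaccharide carbamate phase, for which the two aryl groups and the ester of 9 offer the π-stacking and hydrogen-bond acceptor contacts such phases recognise; the neutral eluent leaves the epimerisable C3 untouched. The (2S,3S) enantiomer would be identified by anomalous-dispersion crystallography or by electronic circular dichroism against calculation, and confirmed by the sign of rotation of 12.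

Step 5
Reactants: 10 ethyl (2S,3S,4Z)-2-(3,4,5-trimethoxyphenyl)-4-(3,4,5-trimethoxybenzylidene)oxolane-3-carboxylate
Product: 11 ethyl (2S,3S,4R)-4-(3,4,5-trimethoxybenzyl)-2-(3,4,5-trimethoxyphenyl)oxolane-3-carboxylate
Conditions: H2 (1 atm), 10% Pd/C, pyridine (0.5 equiv), EtOAc, rt
Reagents that add atoms: none
Why: Heterogeneous hydrogenation with syn delivery of H2 to the less hindered face. The C3 ester sits directly beside C4 while the C2 aryl group on the other face is one atom further away, so hydrogen should enter anti to the ester and leave the benzyl group cis to it (4R), as is usual for 3-substituted 4-benzylidene oxolanes. Pyridine tempers the catalyst so that the benzylic C2–O1 bond should not be hydrogenolysed.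

Step 6
Reactants: 11 ethyl (2S,3S,4R)-4-(3,4,5-trimethoxybenzyl)-2-(3,4,5-trimethoxyphenyl)oxolane-3-carboxylate
Product: 12 [(2S,3R,4R)-4-(3,4,5-trimethoxybenzyl)-2-(3,4,5-trimethoxyphenyl)oxolan-3-yl]methanol
Conditions: LiAlH4, THF, 0 °C; then H2O, aq. NaOH
Reagents that add atoms: none
Why: Ester reduction by LiAlH4; at 0 °C hydride addition is far faster than enolisation, so C3 keeps its configuration. The aryl methyl ethers and the oxolane are inert to the reagent.

## Compound list

1 | 3,4,5-trimethoxybenzaldehyde | COc1cc(C=O)cc(OC)c1OC | starting material
2 | diethyl malonate | CCOC(=O)CC(=O)OCC | starting material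
3 | diethyl 2-(3,4,5-trimethoxybenzylidene)malonate | CCOC(=O)C(=Cc1cc(OC)c(OC)c(OC)c1)C(=O)OCC | intermediate
4 | propargyl alcohol (prop-2-yn-1-ol) | C#CCO | starting material
5 | 5-iodo-1,2,3-trimethoxybenzene | COc1cc(I)cc(OC)c1OC | starting material
6 | lithium prop-2-yn-1-olate | [Li+].[O-]CC#C | intermediate
7 | lithium enolate of diethyl 2-[(prop-2-yn-1-yloxy)(3,4,5-trimethoxyphenyl)methyl]malonate (racemic) | [Li+].CCOC(=O)C(=C([O-])OCC)C(OCC#C)c1cc(OC)c(OC)c(OC)c1 | intermediate
8 | diethyl (2RS,4Z)-2-(3,4,5-trimethoxyphenyl)-4-(3,4,5-trimethoxybenzylidene)oxolane-3,3-dicarboxylate (racemic; 2R drawn) | COc1cc(/C=C2\CO[C@H](c3cc(OC)c(OC)c(OC)c3)C2(C(=O)OCC)C(=O)OCC)cc(OC)c1OC | intermediate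
9 | ethyl (2S*,3S*,4Z)-2-(3,4,5-trimethoxyphenyl)-4-(3,4,5-trimethoxybenzylidene)oxolane-3-carboxylate (racemic 2,3-trans ester; 2S,3S drawn) | COc1cc(/C=C2\CO[C@H](c3cc(OC)c(OC)c(OC)c3)[C@H]2C(=O)OCC)cc(OC)c1OC | intermediate
10 | ethyl (2S,3S,4Z)-2-(3,4,5-trimethoxyphenyl)-4-(3,4,5-trimethoxybenzylidene)oxolane-3-carboxylate (single enantiomer) | COc1cc(/C=C2\CO[C@H](c3cc(OC)c(OC)c(OC)c3)[C@H]2C(=O)OCC)cc(OC)c1OC | intermediate
11 | ethyl (2S,3S,4R)-4-(3,4,5-trimethoxybenzyl)-2-(3,4,5-trimethoxyphenyl)oxolane-3-carboxylate | COc1cc(C[C@H]2CO[C@H](c3cc(OC)c(OC)c(OC)c3)[C@H]2C(=O)OCC)cc(OC)c1OC | intermediate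
12 | [(2S,3R,4R)-4-(3,4,5-trimethoxybenzyl)-2-(3,4,5-trimethoxyphenyl)oxolan-3-yl]methanol | COc1cc(C[C@H]2CO[C@H](c3cc(OC)c(OC)c(OC)c3)[C@H]2CO)cc(OC)c1OC | target

## Step count and risk

Total step count: 6. Longest linear sequence: 6 steps (1 to 3 to 8 to 9 to 10 to 11 to 12).

**Step 2 (key step).**
- Risk: the arylpalladium species may alkynylate the terminal alkyne of 6 or 7 directly, before the carbanion attacks. The oxa-Michael equilibrium may lie on the side of 3, because the trimethoxyphenyl group weakens the acceptor, so little 7 is present. Oxidative addition of the electron-rich iodide 5 is also slower than for simple aryl iodides.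
- Fallback: the aryl group is brought in after the ring is made, setting out from 3 and 4 and coming back at 11.
  - Catalytic t-BuOK in THF effects the same oxa-Michael addition and a palladium-free 5-exo-dig closure to racemic diethyl 4-methylidene-2-(3,4,5-trimethoxyphenyl)oxolane-3,3-dicarboxylate F1.
  - Krapcho dealkoxycarbonylation as in step 3 gives racemic ethyl (2S*,3S*)-4-methylidene-2-(3,4,5-trimethoxyphenyl)oxolane-3-carboxylate F2.
  - 9-BBN adds to the methylidene group from the face away from the ester, giving the borane ethyl (2S*,3S*,4R*)-4-[(9-borabicyclo[3.3.1]nonan-9-yl)methyl]-2-(3,4,5-trimethoxyphenyl)oxolane-3-carboxylate F3.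
  - F3 is coupled without isolation with 5 (PdCl2(dppf), K3PO4, THF/DMF/H2O, Suzuki–Miyaura coupling; mild base so that C3 is not epimerised) to racemic ethyl (2S*,3S*,4R*)-4-(3,4,5-trimethoxybenzyl)-2-(3,4,5-trimethoxyphenyl)oxolane-3-carboxylate F4.
  - Separation on the chiral phase of step 4 returns the route at 11.

**Step 3.**
- Risk: the dienolate formed on decarboxylation can be protonated at C7', which moves the double bond into the ring and into conjugation with the ester. The C3 enolate can also expel O1 by β-elimination and open the ring. Equilibration to the trans ester may be incomplete at a temperature low enough to avoid both.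
- Fallback: hydrolysis and decarboxylation in place of nucleophilic dealkylation, setting out from 8 and returning at 9. KOH (1 equiv) in EtOH/H2O cleaves one ester to (2RS,4Z)-3-(ethoxycarbonyl)-2-(3,4,5-trimethoxyphenyl)-4-(3,4,5-trimethoxybenzylidene)oxolane-3-carboxylic acid F5, a mixture of C3 epimers. After acidification it loses CO2 on warming in toluene (80–110 °C) through the cyclic malonic half-ester pathway. No chloride or hydroxide is present at high temperature.

**Step 4.**
- Risk: the enantiomers may not separate well enough on a preparative scale, and half of the material is lost in any case.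
- Fallback: resolution through covalent diastereomers at the end, setting out from 9 and returning at 12.
  - Steps 5 and 6 are run on the racemate. This gives the racemic saturated ester ethyl (2S*,3S*,4R*)-4-(3,4,5-trimethoxybenzyl)-2-(3,4,5-trimethoxyphenyl)oxolane-3-carboxylate F4, already met above, and then racemic [(2S*,3R*,4R*)-4-(3,4,5-trimethoxybenzyl)-2-(3,4,5-trimethoxyphenyl)oxolan-3-yl]methanol F6.
  - Acylation with (1S)-camphanic chloride (pyridine, DMAP, CH2Cl2) gives the (1S)-camphanate of 12 F7 together with the (1S)-camphanate of the enantiomeric alcohol F8.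
  - These diastereomers are separated by crystallisation or on silica, and K2CO3 in MeOH releases 12 from F7.

**Step 5.**
- Risk: facial selectivity may be poor, because the C2 aryl group and the C3 ester shield opposite faces. Palladium may shift the double bond to C3=C4 before reduction, which would erase C3. The benzylic C2–O1 bond may be hydrogenolysed.
- Fallback: reduction before hydrogenation, setting out from 10 and returning at 12. This gives a larger shielding group on C3 that cannot epimerise or conjugate.
  - LiAlH4 (THF, 0 °C) gives [(2S,3R,4Z)-2-(3,4,5-trimethoxyphenyl)-4-(3,4,5-trimethoxybenzylidene)oxolan-3-yl]methanol F9.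
  - TBDPSCl and imidazole give tert-butyl{[(2S,3R,4Z)-2-(3,4,5-trimethoxyphenyl)-4-(3,4,5-trimethoxybenzylidene)oxolan-3-yl]methoxy}diphenylsilane F10.
  - Hydrogenation (H2, Pd/C, pyridine, EtOAc) anti to the silyloxymethyl group gives tert-butyl{[(2S,3R,4R)-4-(3,4,5-trimethoxybenzyl)-2-(3,4,5-trimethoxyphenyl)oxolan-3-yl]methoxy}diphenylsilane F11.
  - TBAF in THF gives 12.

## Further compounds

F1 | step 2 | diethyl (2RS)-4-methylidene-2-(3,4,5-trimethoxyphenyl)oxolane-3,3-dicarboxylate (racemic; 2R drawn) | C=C1CO[C@H](c2cc(OC)c(OC)c(OC)c2)C1(C(=O)OCC)C(=O)OCC
F2 | step 2 | ethyl (2S*,3S*)-4-methylidene-2-(3,4,5-trimethoxyphenyl)oxolane-3-carboxylate (racemic, 2,3-trans) | C=C1CO[C@H](c2cc(OC)c(OC)c(OC)c2)[C@H]1C(=O)OCC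
F3 | step 2 | ethyl (2S*,3S*,4R*)-4-[(9-borabicyclo[3.3.1]nonan-9-yl)methyl]-2-(3,4,5-trimethoxyphenyl)oxolane-3-carboxylate (racemic) | C(B1C2CCCC1CCC2)[C@H]3CO[C@H](c4cc(OC)c(OC)c(OC)c4)[C@H]3C(=O)OCC
F4 | step 2 | ethyl (2S*,3S*,4R*)-4-(3,4,5-trimethoxybenzyl)-2-(3,4,5-trimethoxyphenyl)oxolane-3-carboxylate (racemic) | COc1cc(C[C@H]2CO[C@H](c3cc(OC)c(OC)c(OC)c3)[C@H]2C(=O)OCC)cc(OC)c1OC
F5 | step 3 | (2RS,4Z)-3-(ethoxycarbonyl)-2-(3,4,5-trimethoxyphenyl)-4-(3,4,5-trimethoxybenzylidene)oxolane-3-carboxylic acid (racemic, C3 epimers) | COc1cc(/C=C2\CO[C@H](c3cc(OC)c(OC)c(OC)c3)C2(C(=O)O)C(=O)OCC)cc(OC)c1OC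
F6 | step 4 | [(2S*,3R*,4R*)-4-(3,4,5-trimethoxybenzyl)-2-(3,4,5-trimethoxyphenyl)oxolan-3-yl]methanol (racemic) | COc1cc(C[C@H]2CO[C@H](c3cc(OC)c(OC)c(OC)c3)[C@H]2CO)cc(OC)c1OC
F7 | step 4 | [(2S,3R,4R)-4-(3,4,5-trimethoxybenzyl)-2-(3,4,5-trimethoxyphenyl)oxolan-3-yl]methyl (1S,4R)-camphanate | COc1cc(C[C@H]2CO[C@H](c3cc(OC)c(OC)c(OC)c3)[C@H]2COC(=O)[C@@]45CC[C@@](C)(C(=O)O4)C5(C)C)cc(OC)c1OC
F8 | step 4 | [(2R,3S,4S)-4-(3,4,5-trimethoxybenzyl)-2-(3,4,5-trimethoxyphenyl)oxolan-3-yl]methyl (1S,4R)-camphanate | COc1cc(C[C@@H]2CO[C@@H](c3cc(OC)c(OC)c(OC)c3)[C@@H]2COC(=O)[C@@]45CC[C@@](C)(C(=O)O4)C5(C)C)cc(OC)c1OC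
F9 | step 5 | [(2S,3R,4Z)-2-(3,4,5-trimethoxyphenyl)-4-(3,4,5-trimethoxybenzylidene)oxolan-3-yl]methanol | COc1cc(/C=C2\CO[C@H](c3cc(OC)c(OC)c(OC)c3)[C@H]2CO)cc(OC)c1OC
F10 | step 5 | tert-butyl{[(2S,3R,4Z)-2-(3,4,5-trimethoxyphenyl)-4-(3,4,5-trimethoxybenzylidene)oxolan-3-yl]methoxy}diphenylsilane | COc1cc(/C=C2\CO[C@H](c3cc(OC)c(OC)c(OC)c3)[C@H]2CO[Si](c4ccccc4)(c5ccccc5)C(C)(C)C)cc(OC)c1OC
F11 | step 5 | tert-butyl{[(2S,3R,4R)-4-(3,4,5-trimethoxybenzyl)-2-(3,4,5-trimethoxyphenyl)oxolan-3-yl]methoxy}diphenylsilane | COc1cc(C[C@H]2CO[C@H](c3cc(OC)c(OC)c(OC)c3)[C@H]2CO[Si](c4ccccc4)(c5ccccc5)C(C)(C)C)cc(OC)c1OC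
A1 | alternative 1 | tert-butyl{[(2S,3R)-4-(3,4,5-trimethoxybenzyl)-2-(3,4,5-trimethoxyphenyl)-2,3-dihydrofuran-3-yl]methoxy}dimethylsilane | COc1cc(CC2=CO[C@H](c3cc(OC)c(OC)c(OC)c3)[C@H]2CO[Si](C)(C)C(C)(C)C)cc(OC)c1OC
A2 | alternative 1 | 2-[(tert-butyldimethylsilyloxy)methyl]-1-(3,4,5-trimethoxybenzyl)-3-(3,4,5-trimethoxyphenyl)cyclopropane-1-carbaldehyde (configured at the silyloxymethyl carbon) | O=CC1(Cc2cc(OC)c(OC)c(OC)c2)[C@H](CO[Si](C)(C)C(C)(C)C)C1c3cc(OC)c(OC)c(OC)c3
A3 | alternative 2 | cis-fused 4,8-bis(3,4,5-trimethoxyphenyl)-3,7-dioxabicyclo[3.3.0]octan-2-one | COc1cc([C@@H]3[C@H]2CO[C@H](c4cc(OC)c(OC)c(OC)c4)[C@H]2C(=O)O3)cc(OC)c1OC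
A4 | alternative 2 | (S)-5-(3,4,5-trimethoxyphenyl)furan-2(5H)-one | O=C1C=C[C@@H](c2cc(OC)c(OC)c(OC)c2)O1
A5 | alternative 2 | {[chloro(3,4,5-trimethoxyphenyl)methoxy]methyl}trimethylsilane (racemic) | COc1cc(C(Cl)OC[Si](C)(C)C)cc(OC)c1OC
A6 | alternative 3 | methyl (2S,3S,4Z)-2-(3,4,5-trimethoxyphenyl)-4-(3,4,5-trimethoxybenzylidene)oxolane-3-carboxylate | COc1cc(/C=C2\CO[C@H](c3cc(OC)c(OC)c(OC)c3)[C@H]2C(=O)OC)cc(OC)c1OC
A7 | alternative 3 | methyl (Z)-2-diazo-3-{[(3,4,5-trimethoxybenzyl)oxy]methyl}-4-(3,4,5-trimethoxyphenyl)but-3-enoate | COC(=O)C(=[N+]=[N-])/C(COCc1cc(OC)c(OC)c(OC)c1)=C/c1cc(OC)c(OC)c(OC)c1
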